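The readings stem from a simulated flask for an exercise; noise was put on by code.

- Late in both earlier runs L falls: between 2.00 h and 5.00 h it drops from 16 % to 12 % of the G charged in the green run, and from 14 % to 12 % in the grey run. That fall is the quantity to carry to the new flask, where G is the charge and D is the dissolved form of Z.

| flask | G | Z | remark | time |
|---|---|---|---|---|
| green | 14 mM | 2.5 mM (held) | run made earlier |  |
| grey | 20 mM | 2.5 mM (held) | run made earlier |  |
| flask | 27 mM | 2.5 mM (held) |  | 8.0 h |

| run | time / h | L / % |
|---|---|---|
| green | 0.667 | 11 |
| green | 1.33 | 20 |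
| green | 2.00 | 16 |
| green | 3.00 | 17 |
| green | 4.00 | 15 |
| green | 5.00 | 12 |
| grey | 0.250 | 1 |
| grey | 0.667 | 8 |
| grey | 1.33 | 14 |
| grey | 2.00 | 14 |
| grey | 3.00 | 15 |
| grey | 4.00 | 15 |
| grey | 5.00 | 12 |

(readings scatter by 1.5 percentage points)

- at the start none of Z is in solution
- D is what Z becomes in solution

- cedar: doubling the saturation concentration of Z, all else as stated
- elm: doubling the transfer coefficient of Z, all else as stated

* the L standing at 8.0 h, as a percentage of the G charged
* concentration of D in solution at 2.0 h, in percent of saturation
* the change that raises the amount of L at 8.0 h, in percent of the G charged most ("none" if none brings more than 2 percentage points) (cedar / elm / none)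
* amount of L at 8.0 h, in percent of the G charged, after elm

- My own reckoning takes the main step first, G + D giving L. The green run's first reading implies a rate r = 2.31 mM h⁻¹, and if r lasted to 8.0 h the flask would hold 68.4 % of its G as L.
- The second step is that making stops. The grey run, the nearest in charge, stands at 3.00 mM of L at 3.00 h, and the readings do not say what ended it. Carried unchanged to the flask's charge, that level cuts the number to 11.1 %.
- The third step is the fall, treated as pseudo-first-order. Adding the two runs' readings gives the fall constant λ = 0.0744 h⁻¹, the fall rate of L divided by the L standing. λ is a rate per hour, made by dividing by the 3.00 h between the readings, and only the scale of L cancels in its ratio. It is computed from readings that each carry a scatter of 1.5 percentage points, and my reckoning assumes it steady over the late hours.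
- Over the 5.00 h from that reading to 8.0 h, λ brings my figure for y to 7.66 %.
- The forecast differs from this figure, giving y = 14 %, sat = 18 %, best = none and yb = 11.5 %, with “G is about 48% left” at the end.

The flask gives y = 8.44 %, sat = 72.2 %, best = elm (elm adds 3.4 points, cedar −0.26 points) and yb = 11.8 %.

    Z ⇌ D, rate k1*(csat - [D]) (kL = 5.10 × 10⁻⁴ s⁻¹)
    G + D → L (k = 0.200 M⁻¹ s⁻¹)
    G → Q (k = 5.00 × 10⁻⁴ s⁻¹)
    D + L → J (k = 0.0100 M⁻¹ s⁻¹)
    2 G → X (k = 1.50 × 10⁻⁶ M⁻¹ s⁻¹)
    2 D → E (k = 0.00280 M⁻¹ s⁻¹)

- The forecast and the flask part on G: at 4.00 h the flask holds G 0 % and Q 85.5 %, with L at 11.8 %. From there, λ gives 8.74 % at 8.0 h, against the 8.44 % found. Left standing until 20 h, the same flask is reckoned from 8.44 % to 3.46 %, and its simulated L is 3.03 %, beside J at 11.4 %.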